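The rate constants come from no measurement.

4 questions were put to me about 3 flasks with one charge and different temperature histories.

    substrate + free catalyst → catalyst intermediate (k1 = 1.4 /M/min, Ea1 = 41.0 kJ/mol)
    catalyst intermediate → free catalyst + product (k2 = 0.29 /min, Ea2 = 81.0 kJ/mol)
    (constants at 25 °C)

| setting | elm | larch | ash |
|---|---|---|---|
| substrate | 0.10 M | 0.10 M | 0.10 M |
| free catalyst | 0.20 mM | 0.20 mM | 0.20 mM |
| temperature | 25 °C |  | 0 °C |
| time | 10 d | 10 d | 10 d |
| remark |  | at 25 °C until 5.0 d, from then on at 0 °C |  |

- constants are those at 25 °C; use the activation energies for any other temperature

- the best flask by amount of product, in percent of the substrate charged; "all alike" if 1.5 percentage points covers them all (elm / larch / ash / all alike)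
- amount of product at the end, in percent of the substrate charged, elm
- amount of product at the end, in percent of the substrate charged, larch
- amount of product at the end, in percent of the substrate charged, ash

The second step gives the catalyst back, so I wrote its balance: free catalyst plus catalyst intermediate stay equal to the catalyst charged. I took the intermediate as made as fast as it is used up, which gave

load (bound share of the catalyst) = substrate / (substrate + load constant)

I carried the load constant (the Michaelis constant), which is the second-step rate constant over the first-step one. It was 0.207 M at 25 °C, and at a substrate concentration equal to it half the catalyst is bound. At 0 °C the first step is 4.5 times slower and the second 20 times, so it was 0.0473 M. Integrating the rate gave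

capacity = load constant × ln(charge / substrate left) + substrate used

where capacity is second-step constant × catalyst × time.

With the catalyst entirely free, the logarithm term stands by itself and the substrate decays first order. With the catalyst entirely bound, the other term stands by itself and the rate is constant. The real flask must pay both terms, so it reaches less than either extreme.

For ash the capacity was 0.0420 M. The extremes gave 58.8% and 42.0% of the charge as product. The load fell from 67.9% at the start to about 60.2%, and the mean load times the capacity gave 26.9%.

For elm the capacity was 0.835 M, far above the charge. Taking the substrate used as the whole charge gave 97.1%. I placed larch between them without reckoning it, since its capacity per day changes from elm's to ash's at 5.0 d.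

The forecast gave 97.2% for elm, 85.7% for larch and 26.9% for ash, with elm best, “leaving ash far behind and larch gaining only a little after its warm first half”.

The simulation gave 97.2% for elm, 85.8% for larch and 27.0% for ash, so elm was best.

The substrate left in ash, 73% of the charge, gives a load of 60.6%, and ash held 60.7% of its catalyst as intermediate. The neighbouring flask, ash with 8.0 × 10⁻⁴ M of free catalyst, keeps the load constant 0.0473 M, and its capacity is 0.168 M. It ended with 17% of the substrate left and 83.1% as product. That remainder requires a capacity of 0.168 M and gives a load of 26.0%, and this flask held 26.2% of its catalyst as intermediate.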